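## Plan

1. Cuts: in each tetrahydrofuran (O1, C2 aryl, C3 CH2OH, C4 OH and benzyl, C5) the benzylic O1–C2 bond is opened first, then C2–C3 and C4–CH2Ar are cut together; the ring B–ring C biaryl bond is cut last.
2. Feature used: C3, C4, C5 and the C3 hydroxymethyl carbon are the β-carbon, α-carbon, carbonyl carbon and acetal carbon of a 3-alkoxy-5-alkoxybutenolide; C2 is a dithiane (acyl anion) carbon and the C4 benzyl group a benzyl bromide.
3. Forward: the ring B/ring C biaryl is made by Suzuki coupling; its dithiane, the butenolide and the ring A benzyl bromide are joined (unit A). The CH2OSi group on ring C then becomes CH2Br, the electrophile of a second coupling with the ring D dithiane (unit B).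
4. Both dithianes are then hydrolysed, both keto lactone acetals reduced and both tetrahydrofurans closed at O1–C2 in the same three operations; one hydrogenolysis ends the route.
5. Stereochemistry: the (5R) menthyl acetal (from (−)-menthol, by crystallisation) sends the dithiane anti (C3); the dithianyl group sends the benzyl bromide anti (C4); C2 settles trans to the C3 CH2OH group when the ring closes reversibly through the benzylic cation.
6. Phenols travel as benzyl ethers and the tertiary hydroxyls as benzyloxymethyl (BOM) ethers, so the acid-sensitive olivil-type rings meet only a neutral final deprotection.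

Key step: step 13

Conventions: Men = (1R,2S,5R)-2-isopropyl-5-methylcyclohexyl (l-menthyl). Lactone positions follow furanone numbering (C2 carbonyl, C3 α, C4 β, C5 acetal). Ring A = benzyl ring on C4 of unit A; ring B = aryl on C2 of unit A; ring C = biaryl partner of ring B and benzyl ring on C4 of unit B; ring D = aryl on C2 of unit B.

## Route

Step 1
Reactants: 1 furfural
Product: 2 5-hydroxyfuran-2(5H)-one (racemic cyclic hemiacetal)
Conditions: O2, rose bengal (cat.), hν (visible), MeOH, 20 °C
Reagents that add atoms: oxygen, O=O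
Why: Dye-sensitised singlet-oxygen [4+2] cycloaddition to the furan, followed by methanolytic fragmentation in which the formyl carbon leaves as methyl formate, is the standard photooxygenation route to this hydroxybutenolide.

Step 2
Reactants: 2 5-hydroxyfuran-2(5H)-one; 3 (−)-menthol
Product: 4 (5R)-5-(l-menthyloxy)furan-2(5H)-one
Conditions: p-TsOH (cat.), toluene, reflux (Dean–Stark); crystallisation from petroleum ether, mother liquor re-equilibrated with p-TsOH and recrystallised
Reagents that add atoms: none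
Why: Acid-catalysed acetalisation of the pseudo-acid gives both C5 epimers, and the (5R) epimer should crystallise while acid equilibration of the acetal carbon feeds it (crystallisation-induced asymmetric transformation), so C5 is fixed by the menthol auxiliary.

Step 3
Reactants: 4 (5R)-5-(l-menthyloxy)furan-2(5H)-one
Product: 5 (3S,4R,5R)-3,4-dihydroxy-5-(l-menthyloxy)dihydrofuran-2(3H)-one
Conditions: OsO4 (cat.), NMO, acetone/H2O, 0 °C to rt
Reagents that add atoms: N-methylmorpholine N-oxide, C[N+]1([O-])CCOCC1; water, O; both oxygens are passed on through OsO4, O=[Os](=O)(=O)=O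
Why: Catalytic syn-dihydroxylation of the butenolide alkene should occur anti to the menthyloxy group, and the two new carbinol centres are erased in step 4, so only the untouched C5 acetal matters.

Step 4
Reactants: 5 (3S,4R,5R)-3,4-dihydroxy-5-(l-menthyloxy)dihydrofuran-2(3H)-one
Product: 8 (5R)-3-hydroxy-5-(l-menthyloxy)furan-2(5H)-one, via diacetate 6 (not isolated), via enol acetate 7 (not isolated)
Conditions: Ac2O, Et3N, DMAP (cat.), CH2Cl2, 0 °C to rt; then MeOH, rt
Reagents that add atoms: none
Why: Peracetylation followed by E1cB loss of the β-acetoxy group (the usual behaviour of peracylated aldonolactones towards amine bases) gives the enol acetate, an activated ester that DMAP-catalysed methanolysis cleaves to the enol of the α-keto lactone, and these non-acidic conditions leave the C5 acetal alone.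

Step 5
Reactants: 8 (5R)-3-hydroxy-5-(l-menthyloxy)furan-2(5H)-one
Product: 9 (5R)-3-[(benzyloxy)methoxy]-5-(l-menthyloxy)furan-2(5H)-one
Conditions: BOMCl, iPr2NEt, CH2Cl2, 0 °C to rt
Reagents that add atoms: benzyl chloromethyl ether, ClCOCc1ccccc1
Why: The acidic enol is alkylated on oxygen by the hard chloromethyl ether (Williamson-type O-alkylation), giving the acetal-type enol ether that carries the future C4 oxygen.

Step 6
Reactants: 10 5-bromovanillin
Product: 11 4-(benzyloxy)-3-bromo-5-methoxybenzaldehyde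
Conditions: BnBr, K2CO3, DMF, rt
Reagents that add atoms: benzyl bromide, BrCc1ccccc1
Why: Williamson etherification of the phenoxide protects the phenol in a form that tolerates organolithiums, hydride and mild acid.

Step 7
Reactants: 11 4-(benzyloxy)-3-bromo-5-methoxybenzaldehyde
Product: 12 [4-(benzyloxy)-3-bromo-5-methoxyphenyl]methanol
Conditions: NaBH4, MeOH/THF, 0 °C
Reagents that add atoms: none
Why: Borohydride reduction of the aldehyde leaves the aryl bromide and the ethers untouched.

Step 8
Reactants: 12 [4-(benzyloxy)-3-bromo-5-methoxyphenyl]methanol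
Product: 13 {[4-(benzyloxy)-3-bromo-5-methoxybenzyl]oxy}(tert-butyl)dimethylsilane
Conditions: TBSCl, imidazole, DMF, rt
Reagents that add atoms: tert-butyldimethylsilyl chloride, CC(C)(C)[Si](C)(C)Cl
Why: Silylation masks the benzylic alcohol, the later benzyl bromide carbon of ring C, against n-BuLi and the coupling conditions.

Step 9
Reactants: 13 {[4-(benzyloxy)-3-bromo-5-methoxybenzyl]oxy}(tert-butyl)dimethylsilane
Product: 14 2-[2-(benzyloxy)-5-({[tert-butyl(dimethyl)silyl]oxy}methyl)-3-methoxyphenyl]-4,4,5,5-tetramethyl-1,3,2-dioxaborolane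
Conditions: B2pin2, Pd(dppf)Cl2 (cat.), KOAc, 1,4-dioxane, 85 °C
Reagents that add atoms: bis(pinacolato)diboron, CC1(C)OB(OC1(C)C)B2OC(C)(C)C(C)(C)O2
Why: Miyaura borylation turns the aryl bromide into the boronate partner without touching the silyl or benzyl ethers.

Step 10
Reactants: 11 4-(benzyloxy)-3-bromo-5-methoxybenzaldehyde
Product: 15 2-[4-(benzyloxy)-3-bromo-5-methoxyphenyl]-1,3-dithiane
Conditions: HS(CH2)3SH, BF3·OEt2 (cat.), CH2Cl2, 0 °C to rt
Reagents that add atoms: propane-1,3-dithiol, SCCCS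
Why: Lewis-acid-catalysed thioacetalisation converts the aldehyde into the acyl-anion precursor that will become C2 of unit A.

Step 11
Reactants: 14 ring C pinacol boronate; 15 ring B bromoaryl dithiane
Product: 16 2-{4-(benzyloxy)-3-[2-(benzyloxy)-5-({[tert-butyl(dimethyl)silyl]oxy}methyl)-3-methoxyphenyl]-5-methoxyphenyl}-1,3-dithiane
Conditions: Pd(OAc)2 (cat.), SPhos, K3PO4, toluene/H2O, 90 °C
Reagents that add atoms: none
Why: Suzuki–Miyaura coupling with a bulky biarylphosphine joins the two ortho-alkoxy arenes, and aryl dithianes are tolerated by such catalysts.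

Step 12
Reactants: 17 4-(benzyloxy)-3-methoxybenzyl alcohol
Product: 18 4-(benzyloxy)-3-methoxybenzyl bromide
Conditions: PBr3, Et2O, 0 °C
Reagents that add atoms: phosphorus tribromide, BrP(Br)Br
Why: Bromination of the benzylic alcohol through its phosphite ester gives the ring A electrophile, which is used at once.

Step 13
Reactants: 16 biaryl dithiane; 9 (5R)-3-[(benzyloxy)methoxy]-5-(l-menthyloxy)furan-2(5H)-one; 18 4-(benzyloxy)-3-methoxybenzyl bromide
Product: 21 (3S,4R,5R)-3-[4-(benzyloxy)-3-methoxybenzyl]-3-[(benzyloxy)methoxy]-4-[2-(biaryl)-1,3-dithian-2-yl]-5-(l-menthyloxy)dihydrofuran-2(3H)-one (biaryl as in 16), via lithiated dithiane 19 (not isolated), via lithium enolate 20 (not isolated)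
Conditions: n-BuLi, THF, −78 to −20 °C; then 9, −78 °C; then 18, DMPU, −78 to −30 °C
Reagents that add atoms: none
Why: Proposed new method: 19, a soft sulfur-stabilised benzylic carbanion, should add 1,4 to the captodative enoate of 9 at the β-carbon (future C3 of the tetrahydrofuran), anti to the C5 menthyloxy group, to give the lithium α-alkoxy enolate 20, which benzyl bromide 18 then alkylates on the α-carbon (future C4), anti to the new dithianyl group. The closest known reactions are the tandem conjugate addition–benzylation of lithiated 2-aryl-1,3-dithianes with 5-menthyloxy-2(5H)-furanone itself and the anti-selective C-benzylation of β-substituted α-alkoxy-γ-butyrolactone enolates; new here is that the acceptor already carries the α-oxygen. No ring is closed; two skeletal bonds (dithiane carbon to the β-carbon, α-carbon to CH2Ar) form in one flask. The β-stereocentre (4R) is controlled by the (5R) acetal, whose menthyloxy group shields one face of the flat butenolide, and the quaternary α-centre (3S) by the adjacent dithianyl group, so that benzyl ends up trans to the dithiane and cis to the acetal carbon, as the later cis relation of C3 CH2OH and C4 benzyl requires. The step needs 1,4-addition to outrun 1,2-addition and γ-deprotonation at the acetal C–H despite the electron-releasing 3-alkoxy group; the stabilised hindered anion, the inductively activating γ-acetal and DMPU, which also lets the C-alkylation proceed below −30 °C where retro-Michael loss of the dithiane is slow, should secure this.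

Step 14
Reactants: 21 lactone of unit A with CH2OTBS on ring C
Product: 22 the benzylic alcohol corresponding to 21 (CH2OH on ring C)
Conditions: TBAF, AcOH, THF, 0 °C to rt
Reagents that add atoms: none
Why: Buffered fluoride desilylation frees the primary benzylic alcohol without opening the lactone acetal or disturbing the dithiane.

Step 15
Reactants: 22 benzylic alcohol
Product: 23 the benzylic bromide corresponding to 21 (CH2Br on ring C)
Conditions: CBr4, PPh3, CH2Cl2, 0 °C
Reagents that add atoms: carbon tetrabromide, BrC(Br)(Br)Br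
Why: Appel bromination is neutral, so the acetal, the BOM ether and the fully substituted dithiane survive; the bromide is used without storage.

Step 16
Reactants: 24 4-(benzyloxy)-3-methoxybenzaldehyde
Product: 25 2-[4-(benzyloxy)-3-methoxyphenyl]-1,3-dithiane
Conditions: HS(CH2)3SH, BF3·OEt2 (cat.), CH2Cl2, 0 °C to rt
Reagents that add atoms: propane-1,3-dithiol, SCCCS
Why: Lewis-acid-catalysed thioacetalisation gives the acyl-anion precursor for C2 of unit B (ring D).

Step 17
Reactants: 25 ring D dithiane; 9 (5R)-3-[(benzyloxy)methoxy]-5-(l-menthyloxy)furan-2(5H)-one; 23 benzylic bromide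
Product: 28 bis-lactone bis-dithiane: 23 in which CH2Br has become the CH2 on C3 of a second (3S,4R,5R)-3-[(benzyloxy)methoxy]-4-{2-[4-(benzyloxy)-3-methoxyphenyl]-1,3-dithian-2-yl}-5-(l-menthyloxy)dihydrofuran-2(3H)-one, via lithiated dithiane 26 (not isolated), via lithium enolate 27 (not isolated)
Conditions: 25 (excess), n-BuLi, THF, −78 to −20 °C; then 9, −78 °C; then 23, DMPU, −78 to −30 °C
Reagents that add atoms: none
Why: Proposed new method: this is the conjugate addition–enolate benzylation of step 13 (closest known type: tandem addition of lithiated aryl dithianes to 5-menthyloxy-2(5H)-furanone with benzyl bromide quench) with 23 as the electrophile, so 26 should add to 9 anti to the menthyloxy group and enolate 27 should be alkylated anti to the dithianyl group, while 23 offers the enolate no acidic proton and only a hindered α-quaternary lactone carbonyl.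

Step 18
Reactants: 28 bis-lactone bis-dithiane
Product: 29 bis(aryl ketone) bis-lactone (both dithianes replaced by C=O)
Conditions: Hg(ClO4)2, CaCO3, THF/H2O, 0 °C to rt
Reagents that add atoms: water, O
Why: Thiophilic mercury-assisted hydrolysis (the unmasking step of Corey–Seebach umpolung) is fast for hindered 2,2-disubstituted dithianes, and the carbonate buffer protects the menthyl acetals and BOM ethers.

Step 19
Reactants: 29 bis(aryl ketone) bis-lactone
Product: 30 hexaol (per unit ArCH(OH)–CH(CH2OH)–C(OBOM)(CH2Ar′)–CH2OH, benzylic carbinols as epimer mixtures)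
Conditions: LiAlH4, THF, 0 °C to rt
Reagents that add atoms: none
Why: Hydride reduction converts both ketones into benzylic carbinols and opens each lactone acetal to two primary alcohols with release of menthol, the transient aldehyde being reduced faster than its α-centre can epimerise.

Step 20
Reactants: 30 hexaol
Product: 31 hexa-protected target (four aryl benzyl ethers, two tertiary BOM ethers, both tetrahydrofurans (2S,3R,4S))
Conditions: CSA (cat.), CH2Cl2, 0 °C to rt
Reagents that add atoms: none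
Why: Acid ionises each benzylic carbinol to a p-alkoxybenzylic cation that the C5 hydroxyl captures in a 5-exo cyclodehydration (the C3 hydroxymethyl and the C4 oxygen could only give four-membered rings), and because the closure is reversible each C2 should settle as (S), aryl trans to the C3 hydroxymethyl group, while catalytic acid at low temperature is meant to spare the BOM ethers and avoid Friedel–Crafts capture by rings A and C.

Step 21
Reactants: 31 hexa-protected target
Product: 32 CNP0269573.1
Conditions: H2 (1 atm), Pd(OH)2/C, EtOAc/MeOH, rt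
Reagents that add atoms: none
Why: Hydrogenolysis cleaves the four aryl benzyl ethers and the benzyl–oxygen bonds of both BOM groups, whose hemiformals then lose formaldehyde, under neutral conditions that leave the benzylic ring ethers and all six stereocentres untouched.

## Compound list

1 | furfural | O=Cc1ccco1 | starting material
2 | 5-hydroxyfuran-2(5H)-one (racemic) | O=C1C=CC(O)O1 | intermediate
3 | (−)-menthol, (1R,2S,5R) | CC(C)[C@@H]1CC[C@@H](C)C[C@H]1O | starting material
4 | (5R)-5-(l-menthyloxy)furan-2(5H)-one | O=C1O[C@@H](O[C@@H]2C[C@H](C)CC[C@H]2C(C)C)C=C1 | intermediate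
5 | (3S,4R,5R)-3,4-dihydroxy-5-(l-menthyloxy)dihydrofuran-2(3H)-one | O=C1O[C@@H](O[C@@H]2C[C@H](C)CC[C@H]2C(C)C)[C@H](O)[C@@H]1O | intermediate
6 | (3S,4R,5R)-3,4-diacetoxy-5-(l-menthyloxy)dihydrofuran-2(3H)-one (not isolated) | O=C1O[C@@H](O[C@@H]2C[C@H](C)CC[C@H]2C(C)C)[C@H](OC(C)=O)[C@@H]1OC(C)=O | intermediate
7 | (5R)-3-acetoxy-5-(l-menthyloxy)furan-2(5H)-one (not isolated) | O=C1O[C@@H](O[C@@H]2C[C@H](C)CC[C@H]2C(C)C)C=C1OC(C)=O | intermediate
8 | (5R)-3-hydroxy-5-(l-menthyloxy)furan-2(5H)-one | O=C1O[C@@H](O[C@@H]2C[C@H](C)CC[C@H]2C(C)C)C=C1O | intermediate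
9 | (5R)-3-[(benzyloxy)methoxy]-5-(l-menthyloxy)furan-2(5H)-one | O=C1O[C@@H](O[C@@H]2C[C@H](C)CC[C@H]2C(C)C)C=C1OCOCc3ccccc3 | intermediate
10 | 5-bromovanillin | O=Cc1cc(Br)c(O)c(OC)c1 | starting material
11 | 4-(benzyloxy)-3-bromo-5-methoxybenzaldehyde | O=Cc1cc(Br)c(OCc2ccccc2)c(OC)c1 | intermediate
12 | [4-(benzyloxy)-3-bromo-5-methoxyphenyl]methanol | OCc1cc(Br)c(OCc2ccccc2)c(OC)c1 | intermediate
13 | {[4-(benzyloxy)-3-bromo-5-methoxybenzyl]oxy}(tert-butyl)dimethylsilane | CC(C)(C)[Si](C)(C)OCc1cc(Br)c(OCc2ccccc2)c(OC)c1 | intermediate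
14 | ring C pinacol boronate | CC(C)(C)[Si](C)(C)OCc1cc(B2OC(C)(C)C(C)(C)O2)c(OCc3ccccc3)c(OC)c1 | intermediate
15 | 2-[4-(benzyloxy)-3-bromo-5-methoxyphenyl]-1,3-dithiane | COc1cc(C2SCCCS2)cc(Br)c1OCc3ccccc3 | intermediate
16 | biaryl dithiane (ring B dithiane, ring C CH2OTBS) | COc1cc(C2SCCCS2)cc(c1OCc3ccccc3)-c4cc(CO[Si](C)(C)C(C)(C)C)cc(OC)c4OCc5ccccc5 | intermediate
17 | 4-(benzyloxy)-3-methoxybenzyl alcohol | OCc1ccc(OCc2ccccc2)c(OC)c1 | starting material
18 | 4-(benzyloxy)-3-methoxybenzyl bromide | BrCc1ccc(OCc2ccccc2)c(OC)c1 | intermediate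
19 | 2-lithio derivative of 16 (not isolated) | [Li]C1(SCCCS1)c2cc(OC)c(OCc3ccccc3)c(c2)-c4cc(CO[Si](C)(C)C(C)(C)C)cc(OC)c4OCc5ccccc5 | intermediate
20 | lithium enolate from 19 and 9, (4R,5R) (not isolated) | [Li]OC1=C(OCOCc2ccccc2)[C@@H](C3(SCCCS3)c4cc(OC)c(OCc5ccccc5)c(c4)-c6cc(CO[Si](C)(C)C(C)(C)C)cc(OC)c6OCc7ccccc7)[C@H](O[C@@H]8C[C@H](C)CC[C@H]8C(C)C)O1 | intermediate
21 | (3S,4R,5R) lactone of unit A: 3-(ring A benzyl), 3-OBOM, 4-(2-biaryl-1,3-dithian-2-yl), 5-menthyloxy; CH2OTBS on ring C | COc1cc(C[C@@]2(OCOCc3ccccc3)C(=O)O[C@@H](O[C@@H]3C[C@H](C)CC[C@H]3C(C)C)[C@@H]2C4(SCCCS4)c5cc(OC)c(OCc6ccccc6)c(c5)-c7cc(CO[Si](C)(C)C(C)(C)C)cc(OC)c7OCc8ccccc8)ccc1OCc9ccccc9 | intermediate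
22 | as 21, with CH2OH on ring C | COc1cc(C[C@@]2(OCOCc3ccccc3)C(=O)O[C@@H](O[C@@H]3C[C@H](C)CC[C@H]3C(C)C)[C@@H]2C4(SCCCS4)c5cc(OC)c(OCc6ccccc6)c(c5)-c7cc(CO)cc(OC)c7OCc8ccccc8)ccc1OCc9ccccc9 | intermediate
23 | as 21, with CH2Br on ring C | COc1cc(C[C@@]2(OCOCc3ccccc3)C(=O)O[C@@H](O[C@@H]3C[C@H](C)CC[C@H]3C(C)C)[C@@H]2C4(SCCCS4)c5cc(OC)c(OCc6ccccc6)c(c5)-c7cc(CBr)cc(OC)c7OCc8ccccc8)ccc1OCc9ccccc9 | intermediate
24 | 4-(benzyloxy)-3-methoxybenzaldehyde | O=Cc1ccc(OCc2ccccc2)c(OC)c1 | starting material
25 | 2-[4-(benzyloxy)-3-methoxyphenyl]-1,3-dithiane | COc1cc(C2SCCCS2)ccc1OCc3ccccc3 | intermediate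
26 | 2-lithio derivative of 25 (not isolated) | [Li]C1(SCCCS1)c2ccc(OCc3ccccc3)c(OC)c2 | intermediate
27 | lithium enolate from 26 and 9, (4R,5R) (not isolated) | [Li]OC1=C(OCOCc2ccccc2)[C@@H](C3(SCCCS3)c4ccc(OCc5ccccc5)c(OC)c4)[C@H](O[C@@H]6C[C@H](C)CC[C@H]6C(C)C)O1 | intermediate
28 | bis-lactone bis-dithiane (both lactones (3S,4R,5R)) | COc1cc(C[C@@]2(OCOCc3ccccc3)C(=O)O[C@@H](O[C@@H]3C[C@H](C)CC[C@H]3C(C)C)[C@@H]2C4(SCCCS4)c5cc(OC)c(OCc6ccccc6)c(c5)-c7cc(C[C@@]8(OCOCc9ccccc9)C(=O)O[C@@H](O[C@@H]9C[C@H](C)CC[C@H]9C(C)C)[C@@H]8C%10(SCCCS%10)c%11ccc(OCc%12ccccc%12)c(OC)c%11)cc(OC)c7OCc%13ccccc%13)ccc1OCc%14ccccc%14 | intermediate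
29 | bis(aryl ketone) bis-lactone | COc1cc(C[C@@]2(OCOCc3ccccc3)C(=O)O[C@@H](O[C@@H]3C[C@H](C)CC[C@H]3C(C)C)[C@@H]2C(=O)c4cc(OC)c(OCc5ccccc5)c(c4)-c6cc(C[C@@]7(OCOCc8ccccc8)C(=O)O[C@@H](O[C@@H]8C[C@H](C)CC[C@H]8C(C)C)[C@@H]7C(=O)c9ccc(OCc%10ccccc%10)c(OC)c9)cc(OC)c6OCc%11ccccc%11)ccc1OCc%12ccccc%12 | intermediate
30 | hexaol (benzylic carbinol carbons unspecified) | COc1cc(C[C@@](OCOCc2ccccc2)(CO)[C@H](CO)C(O)c3cc(OC)c(OCc4ccccc4)c(c3)-c5cc(C[C@@](OCOCc6ccccc6)(CO)[C@H](CO)C(O)c7ccc(OCc8ccccc8)c(OC)c7)cc(OC)c5OCc9ccccc9)ccc1OCc%10ccccc%10 | intermediate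
31 | hexa-protected target, both rings (2S,3R,4S) | COc1cc(C[C@@]2(OCOCc3ccccc3)CO[C@H](c4cc(OC)c(OCc5ccccc5)c(c4)-c6cc(C[C@@]7(OCOCc8ccccc8)CO[C@H](c9ccc(OCc%10ccccc%10)c(OC)c9)[C@H]7CO)cc(OC)c6OCc%11ccccc%11)[C@H]2CO)ccc1OCc%12ccccc%12 | intermediate
32 | CNP0269573.1 | COc1cc(C[C@@]2(O)CO[C@H](c3cc(OC)c(O)c(-c4cc(C[C@@]5(O)CO[C@H](c6ccc(O)c(OC)c6)[C@H]5CO)cc(OC)c4O)c3)[C@H]2CO)ccc1O | target

## Totals and risks

Total step count: 21. Longest linear sequence: 13 steps (steps 6, 7, 8, 9, 11, 13, 14, 15, 17, 18, 19, 20, 21 from 10; the line from 1 through steps 1 to 5 is equally long).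

Steps most likely to fail:

1. Step 13. The 3-alkoxy group makes the β-carbon less electrophilic, so conjugate addition may become slow enough for γ-deprotonation at the acetal C–H, 1,2-addition, or retro-Michael loss of the dithiane before benzylation to take over. Fallback (known chemistry), setting out from 16 and 4 and returning at 21: 19 is added to the unsubstituted butenolide 4 (THF, −78 °C) and the enolate is protonated to give (4R,5R)-4-(2-biaryl-1,3-dithian-2-yl)-5-(l-menthyloxy)dihydrofuran-2(3H)-one F1. Its potassium enolate (KHMDS, −78 °C, where enolate oxidation outruns sulfide oxidation) is hydroxylated with 2-(phenylsulfonyl)-3-phenyloxaziridine, anti to the dithiane, to give the 3-hydroxy lactone F2. BOMCl/iPr2NEt gives the 3-[(benzyloxy)methoxy] lactone F3. LDA (THF, −78 °C) converts F3 into enolate 20, which is benzylated with 18/DMPU as in step 13 to give 21. The C3 configuration of F2 and F3 does not matter because it is erased in 20, and the oxygen is in place before the benzyl group arrives, so the anti-benzylation still sets C3 correctly.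

2. Step 17. The same sluggish conjugate addition may occur, and any lithiated dithiane left over could attack the lactone of the valuable bromide 23. Fallback (known chemistry), setting out from 25 and 4 and returning at 28: 26 is added to 4 and the enolate protonated to give (4R,5R)-4-{2-[4-(benzyloxy)-3-methoxyphenyl]-1,3-dithian-2-yl}-5-(l-menthyloxy)dihydrofuran-2(3H)-one F4. KHMDS and 2-(phenylsulfonyl)-3-phenyloxaziridine give the 3-hydroxy lactone F5. BOMCl/iPr2NEt gives the 3-[(benzyloxy)methoxy] lactone F6. LDA turns F6 into enolate 27, free of any dithiane anion, which is alkylated with 23/DMPU to give 28.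

3. Step 20. The benzylic cations may be captured by the neighbouring electron-rich benzyl rings (Friedel–Crafts closure to aryltetralins); ionisation may be slow at ring B, whose 4-alkoxy group is twisted out of conjugation by its two ortho substituents; and forcing the acid may cleave the BOM ethers. Fallback, setting out from 29 and returning at 31, which forms O1–C2 by acyl transfer instead of through a cation: both aryl ketones of 29 are reduced (BH3·SMe2 with the CBS oxazaborolidine enantiomer that delivers the (S)-carbinols). K2CO3/NaBH4 in MeOH then lets each benzylic alkoxide take over the adjacent lactone carbonyl, with expulsion of menthol and in situ reduction of the freed aldehyde, giving the bis(5-aryl-4-hydroxymethyl-γ-lactone) F7. DIBAL-H (CH2Cl2, −78 °C) gives the bis-lactol F8, and Et3SiH/BF3·OEt2 (CH2Cl2, −78 °C) removes the lactol hydroxyls through the cyclic oxocarbenium ions to give 31. C2 is then set by the reagent-controlled ketone reduction and carried through with retention.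

## Further compounds

F1 | step 13 | (4R,5R)-4-(2-biaryl-1,3-dithian-2-yl)-5-(l-menthyloxy)dihydrofuran-2(3H)-one (biaryl as in 16) | O=C1C[C@@H](C2(SCCCS2)c3cc(OC)c(OCc4ccccc4)c(c3)-c5cc(CO[Si](C)(C)C(C)(C)C)cc(OC)c5OCc6ccccc6)[C@H](O[C@@H]7C[C@H](C)CC[C@H]7C(C)C)O1
F2 | step 13 | (3R,4R,5R)-3-hydroxy derivative of F1 | O=C1[C@H](O)[C@@H](C2(SCCCS2)c3cc(OC)c(OCc4ccccc4)c(c3)-c5cc(CO[Si](C)(C)C(C)(C)C)cc(OC)c5OCc6ccccc6)[C@H](O[C@@H]7C[C@H](C)CC[C@H]7C(C)C)O1
F3 | step 13 | 3-[(benzyloxy)methoxy] derivative of F1 | O=C1[C@H](OCOCc2ccccc2)[C@@H](C3(SCCCS3)c4cc(OC)c(OCc5ccccc5)c(c4)-c6cc(CO[Si](C)(C)C(C)(C)C)cc(OC)c6OCc7ccccc7)[C@H](O[C@@H]8C[C@H](C)CC[C@H]8C(C)C)O1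
F4 | step 17 | (4R,5R)-4-{2-[4-(benzyloxy)-3-methoxyphenyl]-1,3-dithian-2-yl}-5-(l-menthyloxy)dihydrofuran-2(3H)-one | O=C1C[C@@H](C2(SCCCS2)c3ccc(OCc4ccccc4)c(OC)c3)[C@H](O[C@@H]5C[C@H](C)CC[C@H]5C(C)C)O1
F5 | step 17 | (3R,4R,5R)-3-hydroxy derivative of F4 | O=C1[C@H](O)[C@@H](C2(SCCCS2)c3ccc(OCc4ccccc4)c(OC)c3)[C@H](O[C@@H]5C[C@H](C)CC[C@H]5C(C)C)O1
F6 | step 17 | 3-[(benzyloxy)methoxy] derivative of F4 | O=C1[C@H](OCOCc2ccccc2)[C@@H](C3(SCCCS3)c4ccc(OCc5ccccc5)c(OC)c4)[C@H](O[C@@H]6C[C@H](C)CC[C@H]6C(C)C)O1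
F7 | step 20 | bis(5-aryl-4-hydroxymethyl-3-benzyl-3-BOM-oxy-γ-lactone), C5 carbonyls in place of the ring CH2 groups of 31 | COc1cc(C[C@@]2(OCOCc3ccccc3)C(=O)O[C@H](c4cc(OC)c(OCc5ccccc5)c(c4)-c6cc(C[C@@]7(OCOCc8ccccc8)C(=O)O[C@H](c9ccc(OCc%10ccccc%10)c(OC)c9)[C@H]7CO)cc(OC)c6OCc%11ccccc%11)[C@H]2CO)ccc1OCc%12ccccc%12
F8 | step 20 | bis-lactol of F7 (lactol carbons unspecified) | COc1cc(C[C@@]2(OCOCc3ccccc3)C(O)O[C@H](c4cc(OC)c(OCc5ccccc5)c(c4)-c6cc(C[C@@]7(OCOCc8ccccc8)C(O)O[C@H](c9ccc(OCc%10ccccc%10)c(OC)c9)[C@H]7CO)cc(OC)c6OCc%11ccccc%11)[C@H]2CO)ccc1OCc%12ccccc%12
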